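**Plan**

- Retrosynthetic cuts, in order: the N–CH2 bond between the central spermidine nitrogen and its four-carbon arm (opens the 20-membered ring); the amide C–N bond of the C9b acrylamide and the C8–vinyl bond of the cinnamamide; the C9b–CH=CH bond; the O5–C4a bond; the C4a–C9b and C1–C2 bonds of the cyclohexanone (Diels–Alder).
- Forward order: carbocycle by Diels–Alder of a 2-arylacrolein (from 5-bromosalicylaldehyde) with a 1-amino-3-siloxydiene, then the dihydrofuran ring by phenol oxa-Michael addition, then the Z-acrylate at C9b, the Z-cinnamamide with the hydroxybutyl arm at C8, the nosyl-aminopropyl amide at C9b, and the 20-membered ring last.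
- Enabling feature: the secondary amine nitrogen of the 20-membered ring lies between a (CH2)3 and a (CH2)4 chain, and each chain is anchored by its own Z-amide (three-carbon arm on the C9b acrylamide, four-carbon arm on the C8 cinnamamide). The ring can therefore be closed at N–CH2 with that nitrogen as its acidic 2-nitrobenzenesulfonamide.
- Stereochemistry: C9b comes from the diol-catalysed enantioselective Diels–Alder reaction; C4a is relayed from C9b because the oxa-Michael closure can only give the cis-fused ring; the two Z-alkenes come from a Still–Gennari olefination and a geometry-retaining Suzuki coupling of a Z-iodoacrylamide.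

Key step: step 16

Assumption: the diol catalyst for step 4 is used as the enantiomer that delivers the drawn configuration of 8.

**Route**

Step 1
Reactants: 1 5-bromosalicylaldehyde
Product: 2 2-(benzyloxy)-5-bromobenzaldehyde
Conditions: BnBr, K2CO3, DMF, rt
Reagents that add atoms: benzyl bromide, BrCc1ccccc1
Why: Williamson etherification of the acidic phenol; the benzyl ether is chosen because it should survive the acidic enol-ether hydrolysis, the amine base, hydride and HF of the next steps and can later be removed by a Lewis acid without touching the aryl bromide.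

Step 2
Reactants: 2 2-(benzyloxy)-5-bromobenzaldehyde
Product: 4 2-[2-(benzyloxy)-5-bromophenyl]acetaldehyde, via enol ether 3 (not isolated)
Conditions: Ph3P(CH2OMe)Cl, KOtBu, THF, 0 °C to rt; then 2 M aq. HCl, THF, 50 °C
Reagents that add atoms: (methoxymethyl)triphenylphosphonium chloride, COC[P+](c1ccccc1)(c1ccccc1)c1ccccc1.[Cl-]; water, O
Why: Wittig methoxymethylenation followed by acid hydrolysis of the enol ether is the standard one-carbon homologation of an aryl aldehyde to an arylacetaldehyde, and neither the benzyl ether nor the aryl bromide reacts.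

Step 3
Reactants: 4 2-[2-(benzyloxy)-5-bromophenyl]acetaldehyde
Product: 6 2-[2-(benzyloxy)-5-bromophenyl]prop-2-enal, via Mannich base 5 (not isolated)
Conditions: CH2=NMe2 I, NEt3, CH2Cl2, rt; used at once
Reagents that add atoms: dimethyl(methylene)ammonium iodide, C=[N+](C)C.[I-]
Why: Mannich aminomethylation of the enolisable arylacetaldehyde followed by E1cB loss of dimethylamine is the usual α-methylenation route to 2-arylacroleins, which are used directly because they tend to dimerise.

Step 4
Reactants: 6 2-[2-(benzyloxy)-5-bromophenyl]prop-2-enal; 7 (E)-3-(tert-butyldimethylsilyloxy)-N,N-dimethylbuta-1,3-dien-1-amine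
Product: 8 (1S,2S)-1-[2-(benzyloxy)-5-bromophenyl]-4-(tert-butyldimethylsilyloxy)-2-(dimethylamino)cyclohex-3-ene-1-carbaldehyde
Conditions: 7 (1.5 equiv), trans-2,2-dimethyl-α,α,α′,α′-tetra(1-naphthyl)-1,3-dioxolane-4,5-dimethanol (20 mol %, enantiomer giving (1S,2S)-8), toluene, −78 °C; crude adduct taken on
Reagents that add atoms: none
Why: hydrogen-bond-catalysed enantioselective Diels–Alder reaction of a 1-amino-3-siloxydiene with an α-substituted acrolein, in which the diene CH2 terminus bonds to the acrolein CH2 so that the amino carbon ends next to the new quaternary carbon, and the chiral diol bound to the formyl oxygen shields one face of the dienophile and so sets the quaternary centre (the later C9b); the amino-bearing centre (endo, formyl cis to NMe2) is lost in step 5.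

Step 5
Reactants: 8 (1S,2S)-1-[2-(benzyloxy)-5-bromophenyl]-4-(tert-butyldimethylsilyloxy)-2-(dimethylamino)cyclohex-3-ene-1-carbaldehyde
Product: 11 (R)-4-[2-(benzyloxy)-5-bromophenyl]-4-(hydroxymethyl)cyclohex-2-en-1-one, via amino alcohol 9 (not isolated), via amino ketone 10 (not isolated)
Conditions: LiAlH4, Et2O, −78 to 0 °C; aqueous work-up; then 48% aq. HF, MeCN, 0 °C to rt
Reagents that add atoms: none
Why: hydride reduction of the non-enolisable aldehyde removes the risk of deformylation at the quaternary carbon, and HF then cleaves the silyl enol ether and the resulting β-amino ketone eliminates dimethylamine to the enone, the standard unveiling of aminosiloxydiene cycloadducts, under which benzyl ether and aryl bromide are inert.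

Step 6
Reactants: 11 (R)-4-[2-(benzyloxy)-5-bromophenyl]-4-(hydroxymethyl)cyclohex-2-en-1-one
Product: 13 (4aR,9bR)-8-bromo-9b-(hydroxymethyl)-1,2,4,4a-tetrahydrodibenzo[b,d]furan-3(9bH)-one, via phenol enone 12 (not isolated)
Conditions: BCl3, C6HMe5, CH2Cl2, −78 °C; aq. NaHCO3; then NEt3 (cat.), MeOH, rt
Reagents that add atoms: none
Why: Lewis-acid debenzylation with pentamethylbenzene as cation scavenger frees the phenol without reducing the enone or the aryl bromide, and the phenol then closes the dihydrofuran ring by intramolecular oxa-Michael addition (5-exo-trig), the tethered oxygen reaching only the enone face syn to the aryl group so that C4a is set by the quaternary centre as the cis-fused isomer.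

Step 7
Reactants: 13 (4aR,9bR)-8-bromo-9b-(hydroxymethyl)-1,2,4,4a-tetrahydrodibenzo[b,d]furan-3(9bH)-one
Product: 14 [(4a′R,9b′R)-8′-bromo-1′,2′,4′,4a′-tetrahydro-9b′H-spiro[1,3-dioxolane-2,3′-dibenzo[b,d]furan]-9b′-yl]methanol
Conditions: HOCH2CH2OH, pyridinium p-toluenesulfonate (cat.), benzene, reflux, azeotropic removal of water
Reagents that add atoms: ethylene glycol, OCCO
Why: acid-catalysed ketalisation masks the ketone so that the β-aryloxy ketone cannot open by retro-oxa-Michael reaction under the basic steps that follow, where the freed phenoxide could otherwise add to the new acrylate.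

Step 8
Reactants: 14 [(4a′R,9b′R)-8′-bromo-1′,2′,4′,4a′-tetrahydro-9b′H-spiro[1,3-dioxolane-2,3′-dibenzo[b,d]furan]-9b′-yl]methanol
Product: 15 (4a′R,9b′S)-8′-bromo-1′,2′,4′,4a′-tetrahydro-9b′H-spiro[1,3-dioxolane-2,3′-dibenzo[b,d]furan]-9b′-carbaldehyde
Conditions: Dess–Martin periodinane, pyridine, CH2Cl2, 0 °C to rt
Reagents that add atoms: none
Why: Dess–Martin oxidation of the neopentyl primary alcohol stops cleanly at the aldehyde, which has no α-hydrogen and cannot epimerise, while the buffered conditions spare the ketal.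

Step 9
Reactants: 15 (4a′R,9b′S)-8′-bromo-1′,2′,4′,4a′-tetrahydro-9b′H-spiro[1,3-dioxolane-2,3′-dibenzo[b,d]furan]-9b′-carbaldehyde
Product: 16 methyl (2Z)-3-[(4a′R,9b′S)-8′-bromo-1′,2′,4′,4a′-tetrahydro-9b′H-spiro[1,3-dioxolane-2,3′-dibenzo[b,d]furan]-9b′-yl]prop-2-enoate
Conditions: (CF3CH2O)2P(O)CH2CO2Me, KN(SiMe3)2, 18-crown-6, THF, −78 °C
Reagents that add atoms: methyl bis(2,2,2-trifluoroethoxy)phosphorylacetate, COC(=O)CP(=O)(OCC(F)(F)F)OCC(F)(F)F
Why: Still–Gennari olefination, in which the electron-poor phosphonate and the crown-ether-separated potassium ion make elimination from the kinetic adduct fast and so deliver the Z-enoate.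

Step 10
Reactants: 16 methyl (2Z)-3-[(4a′R,9b′S)-8′-bromo-1′,2′,4′,4a′-tetrahydro-9b′H-spiro[1,3-dioxolane-2,3′-dibenzo[b,d]furan]-9b′-yl]prop-2-enoate
Product: 17 methyl (2Z)-3-[(4a′R,9b′S)-8′-(4,4,5,5-tetramethyl-1,3,2-dioxaborolan-2-yl)-1′,2′,4′,4a′-tetrahydro-9b′H-spiro[1,3-dioxolane-2,3′-dibenzo[b,d]furan]-9b′-yl]prop-2-enoate
Conditions: B2pin2, PdCl2(dppf) (5 mol %), KOAc, 1,4-dioxane, 80 °C
Reagents that add atoms: bis(pinacolato)diboron, CC1(C)OB(OC1(C)C)B1OC(C)(C)C(C)(C)O1
Why: Miyaura borylation of the aryl bromide, whose weak acetate base leaves the methyl ester, the ketal and the Z-enoate untouched.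

Step 11
Reactants: 18 (Z)-3-iodoacrylic acid; 19 4-aminobutan-1-ol
Product: 20 (Z)-N-(4-hydroxybutyl)-3-iodoprop-2-enamide
Conditions: N-(3-dimethylaminopropyl)-N′-ethylcarbodiimide hydrochloride (EDC·HCl), 1-hydroxybenzotriazole, CH2Cl2, 0 °C
Reagents that add atoms: none
Why: carbodiimide amide coupling in which the amine is acylated far faster than the hydroxyl, the low temperature keeping the amine from adding to the β-iodo position, so the Z-vinyl iodide is carried through unchanged.

Step 12
Reactants: 17 methyl (2Z)-3-[(4a′R,9b′S)-8′-(4,4,5,5-tetramethyl-1,3,2-dioxaborolan-2-yl)-1′,2′,4′,4a′-tetrahydro-9b′H-spiro[1,3-dioxolane-2,3′-dibenzo[b,d]furan]-9b′-yl]prop-2-enoate; 20 (Z)-N-(4-hydroxybutyl)-3-iodoprop-2-enamide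
Product: 21 methyl (2Z)-3-[(4a′R,9b′S)-8′-[(1Z)-3-(4-hydroxybutylamino)-3-oxoprop-1-enyl]-1′,2′,4′,4a′-tetrahydro-9b′H-spiro[1,3-dioxolane-2,3′-dibenzo[b,d]furan]-9b′-yl]prop-2-enoate
Conditions: Pd(PPh3)4 (5 mol %), aq. K3PO4, THF, 45 °C, dark
Reagents that add atoms: none
Why: Suzuki–Miyaura coupling of the arylboronate with the Z-vinyl iodide, in which oxidative addition to zerovalent palladium and reductive elimination both retain alkene geometry, so the Z-cinnamamide and the four-carbon arm are installed together under conditions mild enough for the methyl ester.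

Step 13
Reactants: 21 methyl (2Z)-3-[(4a′R,9b′S)-8′-[(1Z)-3-(4-hydroxybutylamino)-3-oxoprop-1-enyl]-1′,2′,4′,4a′-tetrahydro-9b′H-spiro[1,3-dioxolane-2,3′-dibenzo[b,d]furan]-9b′-yl]prop-2-enoate
Product: 22 (2Z)-3-[(4a′R,9b′S)-8′-[(1Z)-3-(4-hydroxybutylamino)-3-oxoprop-1-enyl]-1′,2′,4′,4a′-tetrahydro-9b′H-spiro[1,3-dioxolane-2,3′-dibenzo[b,d]furan]-9b′-yl]prop-2-enoic acid
Conditions: LiOH, THF/MeOH/H2O, rt; then aq. HCl to pH 4, 0 °C
Reagents that add atoms: lithium hydroxide, [Li+].[OH-]
Why: saponification of the only ester, the secondary amide, both Z-alkenes and (with cold, mild acidification) the ketal being stable to these conditions.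

Step 14
Reactants: 23 propane-1,3-diamine; 24 2-nitrobenzenesulfonyl chloride
Product: 25 N-(3-aminopropyl)-2-nitrobenzenesulfonamide
Conditions: 23 (6 equiv), CH2Cl2, 0 °C, slow addition of 24
Reagents that add atoms: none
Why: sulfonylation of a symmetrical diamine used in large excess stops at the mono-sulfonamide, the excess diamine also taking up the HCl.

Step 15
Reactants: 22 (2Z)-3-[(4a′R,9b′S)-8′-[(1Z)-3-(4-hydroxybutylamino)-3-oxoprop-1-enyl]-1′,2′,4′,4a′-tetrahydro-9b′H-spiro[1,3-dioxolane-2,3′-dibenzo[b,d]furan]-9b′-yl]prop-2-enoic acid; 25 N-(3-aminopropyl)-2-nitrobenzenesulfonamide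
Product: 26 seco bis-Z-amide: ethylene ketal of the (4aR,9bS) tricycle bearing at C9b the (Z)-N-[3-(2-nitrobenzenesulfonamido)propyl]acrylamide and at C8 the (Z)-N-(4-hydroxybutyl)acrylamide
Conditions: EDC·HCl, 1-hydroxybenzotriazole, DMF, 0 °C to rt
Reagents that add atoms: none
Why: carbodiimide and hydroxybenzotriazole amide coupling in which the primary amine of 25 outcompetes the remote hydroxyl and the sulfonamide N–H, fixing the three-carbon arm on the C9b acrylamide so that the order of the two arms is settled before ring closure.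

Step 16
Reactants: 26 seco bis-Z-amide (nosyl-aminopropyl arm at the C9b acrylamide; hydroxybutyl arm at the C8 cinnamamide)
Product: 27 N-(2-nitrobenzenesulfonyl) 20-membered macrocycle ketal (sulfonamide nitrogen bonded to the terminal CH2 of the butyl arm; 4aR 9bS core; both enamides Z)
Conditions: PPh3, diisopropyl azodicarboxylate, toluene/THF, rt, slow addition of 26 by syringe pump, final concentration about 2 mM, dark
Reagents that add atoms: none
Why: Fukuyama–Mitsunobu alkylation: the betaine from PPh3 and the azodicarboxylate deprotonates the 2-nitrobenzenesulfonamide, the hydroxyl of the four-carbon arm becomes an alkoxyphosphonium ion, and the sulfonamide anion displaces Ph3P=O by SN2 at the primary carbon to form the central N–CH2 bond. The closest known reaction type is the intramolecular Mitsunobu N-alkylation of nitrobenzenesulfonamides used to close medium and large polyamine lactam rings. The 20-membered ring closes in a 20-exo-tet mode, helped by the two Z-enamides, which turn both arms toward the same side of the rigid tricyclic core. No stereocentre is formed and none is at risk, because C9b is quaternary, C4a is not acidic while the ketone is ketalised, and substitution takes place at a CH2 group. The step needs N-alkylation of the sulfonamide over the two amides and ring closure over oligomerisation: only the sulfonamide N–H is acidic enough to enter the Mitsunobu cycle, the hydroxyl sits on the four-carbon arm so that attack by its own amide oxygen would need a seven-membered ring, and slow addition at high dilution keeps the reaction intramolecular.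

Step 17
Reactants: 27 N-(2-nitrobenzenesulfonyl) 20-membered macrocycle ketal
Product: 28 macrocyclic secondary amine ethylene ketal (4aR 9bS core; both enamides Z)
Conditions: PhSH, K2CO3, MeCN, rt, degassed, dark
Reagents that add atoms: none
Why: Fukuyama deprotection, in which the thiolate adds at the sulfonyl-bearing carbon of the nitroarene (Meisenheimer complex) and SO2 and the amine are expelled at room temperature; the acrylamides are poor thiol acceptors and oxygen and light are excluded to avoid thiyl-radical isomerisation of the Z-alkenes.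

Step 18
Reactants: 28 macrocyclic secondary amine ethylene ketal
Product: 29 target CNP0159470.1 (4aR 9bS; both enamides Z)
Conditions: 1 M aq. HCl, THF, rt; then aq. NaHCO3
Reagents that add atoms: water, O
Why: acid-catalysed ketal hydrolysis with the amine protonated and inert, the Z-enamides being stable to dilute acid at room temperature and the cis-fused β-aryloxy ketone being the stable closed form.

**Compound list**

1 | 5-bromosalicylaldehyde | O=Cc1cc(Br)ccc1O | starting material
2 | 2-(benzyloxy)-5-bromobenzaldehyde | O=Cc1cc(Br)ccc1OCc1ccccc1 | intermediate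
3 | 1-(benzyloxy)-4-bromo-2-(2-methoxyethenyl)benzene, E/Z mixture (enol ether, formed in the flask) | COC=Cc1cc(Br)ccc1OCc1ccccc1 | intermediate
4 | 2-[2-(benzyloxy)-5-bromophenyl]acetaldehyde | O=CCc1cc(Br)ccc1OCc1ccccc1 | intermediate
5 | 2-[2-(benzyloxy)-5-bromophenyl]-3-(dimethylamino)propanal, racemic (Mannich base, formed in the flask) | O=CC(CN(C)C)c1cc(Br)ccc1OCc1ccccc1 | intermediate
6 | 2-[2-(benzyloxy)-5-bromophenyl]prop-2-enal | C=C(C=O)c1cc(Br)ccc1OCc1ccccc1 | intermediate
7 | (E)-3-(tert-butyldimethylsilyloxy)-N,N-dimethylbuta-1,3-dien-1-amine | CN(C)/C=C/C(=C)O[Si](C)(C)C(C)(C)C | starting material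
8 | (1S,2S)-1-[2-(benzyloxy)-5-bromophenyl]-4-(tert-butyldimethylsilyloxy)-2-(dimethylamino)cyclohex-3-ene-1-carbaldehyde | O=C[C@]1(c2cc(Br)ccc2OCc2ccccc2)CCC(O[Si](C)(C)C(C)(C)C)=C[C@@H]1N(C)C | intermediate
9 | [(1S,2S)-1-[2-(benzyloxy)-5-bromophenyl]-4-(tert-butyldimethylsilyloxy)-2-(dimethylamino)cyclohex-3-en-1-yl]methanol (amino alcohol, formed in the flask) | OC[C@]1(c2cc(Br)ccc2OCc2ccccc2)CCC(O[Si](C)(C)C(C)(C)C)=C[C@@H]1N(C)C | intermediate
10 | (3S,4S)-4-[2-(benzyloxy)-5-bromophenyl]-3-(dimethylamino)-4-(hydroxymethyl)cyclohexan-1-one (amino ketone, formed in the flask) | OC[C@]1(c2cc(Br)ccc2OCc2ccccc2)CCC(=O)C[C@@H]1N(C)C | intermediate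
11 | (R)-4-[2-(benzyloxy)-5-bromophenyl]-4-(hydroxymethyl)cyclohex-2-en-1-one | O=C1CC[C@](CO)(c2cc(Br)ccc2OCc2ccccc2)C=C1 | intermediate
12 | (R)-4-(5-bromo-2-hydroxyphenyl)-4-(hydroxymethyl)cyclohex-2-en-1-one (phenol enone, formed in the flask) | O=C1CC[C@](CO)(c2cc(Br)ccc2O)C=C1 | intermediate
13 | (4aR,9bR)-8-bromo-9b-(hydroxymethyl)-1,2,4,4a-tetrahydrodibenzo[b,d]furan-3(9bH)-one, cis-fused | O=C1CC[C@]2(CO)c3cc(Br)ccc3O[C@@H]2C1 | intermediate
14 | [(4a′R,9b′R)-8′-bromo-1′,2′,4′,4a′-tetrahydro-9b′H-spiro[1,3-dioxolane-2,3′-dibenzo[b,d]furan]-9b′-yl]methanol (ethylene ketal of 13) | O1CCOC12CC[C@]3(CO)c4cc(Br)ccc4O[C@@H]3C2 | intermediate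
15 | (4a′R,9b′S)-8′-bromo-1′,2′,4′,4a′-tetrahydro-9b′H-spiro[1,3-dioxolane-2,3′-dibenzo[b,d]furan]-9b′-carbaldehyde | O1CCOC12CC[C@]3(C=O)c4cc(Br)ccc4O[C@@H]3C2 | intermediate
16 | methyl (2Z)-3-[(4a′R,9b′S)-8′-bromo-1′,2′,4′,4a′-tetrahydro-9b′H-spiro[1,3-dioxolane-2,3′-dibenzo[b,d]furan]-9b′-yl]prop-2-enoate | O1CCOC12CC[C@]3(/C=C\C(=O)OC)c4cc(Br)ccc4O[C@@H]3C2 | intermediate
17 | pinacol boronate of 16 (Bpin at C8′ in place of Br) | O1CCOC12CC[C@]3(/C=C\C(=O)OC)c4cc(B5OC(C)(C)C(C)(C)O5)ccc4O[C@@H]3C2 | intermediate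
18 | (Z)-3-iodoacrylic acid | OC(=O)/C=C\I | starting material
19 | 4-aminobutan-1-ol | NCCCCO | starting material
20 | (Z)-N-(4-hydroxybutyl)-3-iodoprop-2-enamide | OCCCCNC(=O)/C=C\I | intermediate
21 | methyl Z-enoate at C9b with (Z)-N-(4-hydroxybutyl)acrylamide at C8, ethylene ketal, (4aR,9bS) core | O1CCOC12CC[C@]3(/C=C\C(=O)OC)c4cc(/C=C\C(=O)NCCCCO)ccc4O[C@@H]3C2 | intermediate
22 | Z-acrylic acid at C9b with (Z)-N-(4-hydroxybutyl)acrylamide at C8, ethylene ketal, (4aR,9bS) core | O1CCOC12CC[C@]3(/C=C\C(=O)O)c4cc(/C=C\C(=O)NCCCCO)ccc4O[C@@H]3C2 | intermediate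
23 | propane-1,3-diamine | NCCCN | starting material
24 | 2-nitrobenzenesulfonyl chloride | O=S(=O)(Cl)c1ccccc1[N+](=O)[O-] | starting material
25 | N-(3-aminopropyl)-2-nitrobenzenesulfonamide | NCCCNS(=O)(=O)c1ccccc1[N+](=O)[O-] | intermediate
26 | seco bis-Z-amide: (Z)-N-[3-(2-nitrobenzenesulfonamido)propyl]acrylamide at C9b, (Z)-N-(4-hydroxybutyl)acrylamide at C8, ethylene ketal, (4aR,9bS) core | O1CCOC12CC[C@]3(/C=C\C(=O)NCCCNS(=O)(=O)c4ccccc4[N+](=O)[O-])c4cc(/C=C\C(=O)NCCCCO)ccc4O[C@@H]3C2 | intermediate
27 | N-(2-nitrobenzenesulfonyl) 20-membered macrocycle, ethylene ketal, (4aR,9bS) core, both enamides Z | O1CCOC12CC[C@]34/C=C\C(=O)NCCCN(S(=O)(=O)c5ccccc5[N+](=O)[O-])CCCCNC(=O)/C=C\c5ccc(c3c5)O[C@@H]4C2 | intermediate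
28 | macrocyclic secondary amine, ethylene ketal, (4aR,9bS) core, both enamides Z | O1CCOC12CC[C@]34/C=C\C(=O)NCCCNCCCCNC(=O)/C=C\c5ccc(c3c5)O[C@@H]4C2 | intermediate
29 | CNP0159470.1: (4aR,9bS)-hexahydrodibenzofuran-3-one bridged from C9b to C8 by the (Z,Z)-bis(acryloyl)spermidine chain | O=C1CC[C@]23/C=C\C(=O)NCCCNCCCCNC(=O)/C=C\c4ccc(c2c4)O[C@@H]3C1 | target

**Step count and risks**

Total: 18 steps. Longest linear sequence: 16 steps from 5-bromosalicylaldehyde (steps 1–10, 12, 13, 15–18); steps 11 and 14 each make a side-chain piece in one step.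

Steps most likely to fail:

1. Step 4. The uncatalysed cycloaddition of the very reactive diene may compete with the hydrogen-bonded pathway and erode facial selectivity, or the ortho-substituted dienophile may react sluggishly at −78 °C and dimerise instead. The fallback sets out from 6 and returns at 11, with the face controlled by an auxiliary on the diene instead of a catalyst. (2S,5S)-2,5-Diphenylpyrrolidine is condensed with 4-methoxybut-3-en-2-one to the vinylogous amide (E)-4-[(2S,5S)-2,5-diphenylpyrrolidin-1-yl]but-3-en-2-one F1. KN(SiMe3)2 and TBSCl convert it into the chiral diene (2S,5S)-1-[(1E)-3-(tert-butyldimethylsilyloxy)buta-1,3-dienyl]-2,5-diphenylpyrrolidine F2. Thermal cycloaddition of F2 with 6 in toluene between −20 °C and rt, with the C2-symmetric pyrrolidine blocking one diene face, should give the cycloadduct (1S,2S)-1-[2-(benzyloxy)-5-bromophenyl]-4-(tert-butyldimethylsilyloxy)-2-[(2S,5S)-2,5-diphenylpyrrolidin-1-yl]cyclohex-3-ene-1-carbaldehyde F3. LiAlH4 reduction to the amino alcohol F4, then HF in MeCN by way of the amino ketone F5, should release 11 and the recoverable pyrrolidine. The auxiliary enantiomer is the one that delivers the required quaternary configuration and is drawn as (2S,5S) by assumption; its sense of induction is inferred from 2-alkylacroleins, and if the antipode of 11 should form, the (2R,5R)-pyrrolidine is used with nothing else changed.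

2. Step 16. Intermolecular alkylation may lead to oligomers, or the alkoxyphosphonium ion may be consumed by elimination before the sulfonamide reaches it. The fallback sets out from 26 and returns at 27, separating activation from ring closure. An Appel reaction (CBr4, PPh3, CH2Cl2, 0 °C) converts the hydroxybutyl arm into the primary bromide, the seco bromide F6. Cs2CO3 with Bu4NI in DMF at 50 °C under syringe-pump dilution then alkylates the caesium sulfonamide intramolecularly; the amide N–H groups are not deprotonated by carbonate.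

3. Step 9. Addition of the phosphonate anion to the congested neopentyl aldehyde may be slow and the Z-selectivity may erode. The fallback sets out from 15 and returns at 16, taking the Z geometry from a cis-hydrogenation instead of an olefination. Ohira–Bestmann homologation (dimethyl (1-diazo-2-oxopropyl)phosphonate, K2CO3, MeOH, rt) gives the terminal alkyne (4a′R,9b′S)-8′-bromo-9b′-ethynyl-1′,2′,4′,4a′-tetrahydro-9b′H-spiro[1,3-dioxolane-2,3′-dibenzo[b,d]furan] F7. Deprotonation with LiN(iPr)2 in THF at −78 °C and trapping with ClCO2Me gives the ynoate methyl 3-[(4a′R,9b′S)-8′-bromo-1′,2′,4′,4a′-tetrahydro-9b′H-spiro[1,3-dioxolane-2,3′-dibenzo[b,d]furan]-9b′-yl]prop-2-ynoate F8. Semihydrogenation over lead-poisoned Pd/CaCO3 with quinoline in EtOAc (Lindlar reduction), which tolerates the aryl bromide, gives 16.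

**Further compounds**

F1 | step 4 | (E)-4-[(2S,5S)-2,5-diphenylpyrrolidin-1-yl]but-3-en-2-one | CC(=O)/C=C/N1[C@H](c2ccccc2)CC[C@H]1c1ccccc1
F2 | step 4 | (2S,5S)-1-[(1E)-3-(tert-butyldimethylsilyloxy)buta-1,3-dienyl]-2,5-diphenylpyrrolidine | C=C(O[Si](C)(C)C(C)(C)C)/C=C/N1[C@H](c2ccccc2)CC[C@H]1c1ccccc1
F3 | step 4 | (1S,2S)-1-[2-(benzyloxy)-5-bromophenyl]-4-(tert-butyldimethylsilyloxy)-2-[(2S,5S)-2,5-diphenylpyrrolidin-1-yl]cyclohex-3-ene-1-carbaldehyde | O=C[C@]1(c2cc(Br)ccc2OCc2ccccc2)CCC(O[Si](C)(C)C(C)(C)C)=C[C@@H]1N3[C@H](c4ccccc4)CC[C@H]3c3ccccc3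
F4 | step 4 | [(1S,2S)-1-[2-(benzyloxy)-5-bromophenyl]-4-(tert-butyldimethylsilyloxy)-2-[(2S,5S)-2,5-diphenylpyrrolidin-1-yl]cyclohex-3-en-1-yl]methanol | OC[C@]1(c2cc(Br)ccc2OCc2ccccc2)CCC(O[Si](C)(C)C(C)(C)C)=C[C@@H]1N3[C@H](c4ccccc4)CC[C@H]3c3ccccc3
F5 | step 4 | (3S,4S)-4-[2-(benzyloxy)-5-bromophenyl]-3-[(2S,5S)-2,5-diphenylpyrrolidin-1-yl]-4-(hydroxymethyl)cyclohexan-1-one | OC[C@]1(c2cc(Br)ccc2OCc2ccccc2)CCC(=O)C[C@@H]1N3[C@H](c4ccccc4)CC[C@H]3c3ccccc3
F6 | step 16 | seco bromide: 26 with the terminal OH of the butyl arm replaced by Br | O1CCOC12CC[C@]3(/C=C\C(=O)NCCCNS(=O)(=O)c4ccccc4[N+](=O)[O-])c4cc(/C=C\C(=O)NCCCCBr)ccc4O[C@@H]3C2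
F7 | step 9 | (4a′R,9b′S)-8′-bromo-9b′-ethynyl-1′,2′,4′,4a′-tetrahydro-9b′H-spiro[1,3-dioxolane-2,3′-dibenzo[b,d]furan] | O1CCOC12CC[C@]3(C#C)c4cc(Br)ccc4O[C@@H]3C2
F8 | step 9 | methyl 3-[(4a′R,9b′S)-8′-bromo-1′,2′,4′,4a′-tetrahydro-9b′H-spiro[1,3-dioxolane-2,3′-dibenzo[b,d]furan]-9b′-yl]prop-2-ynoate | O1CCOC12CC[C@]3(C#CC(=O)OC)c4cc(Br)ccc4O[C@@H]3C2
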